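**Retrosynthetic overview**

1. The target comes from its 4-O-methyl ether by chloride demethylation. Ring A, the 5-ylidenefuran-2(5H)-one, is the only ring that is built, and it is closed in the penultimate step; both furans are bought.
2. The strategy rests on one feature of ring A: lactone oxygen O1 is bonded to the exocyclic ylidene carbon C5 and lies cis (Z) to the side chain across C5=CH. That is the anti-addition pattern of a CO2H group across a C≡C bond, so ring A ⇒ a (2E)-3-methoxy-2-methylalk-2-en-4-ynoic acid by silver-catalysed 5-exo-dig formation of the O1–C5 bond.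
3. Enynoic acid ⇒ alkynyl β-keto ester (O-methylation that places the ester cis to the alkyne, then saponification) ⇒ ynal + methyl propanoate (aldol, oxidation) ⇒ α-methyl aldehyde (Corey–Fuchs, formylation).
4. Aldehyde ⇒ (S)-2-methylhept-6-yn-1-ol + a difuryl (E)-vinyl iodide; zirconium-catalysed carboalumination and palladium-catalysed alkenyl–alkenyl coupling set the (E,E)-diene in one flask.
5. Alkynol ⇒ (R)-3-bromo-2-methylpropan-1-ol (sole source of the stereocenter) + a silylbutynyl Grignard reagent; vinyl iodide ⇒ 3,4-dibromofuran + furan-3-carbaldehyde.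

Key step: step 16

Remark on the chemistry: (R)-3-bromo-2-methylpropan-1-ol, the bromohydrin of the Roche ester series sold as either enantiomer, is taken as the chiral starting material. Its stereocenter is never a reacting atom; the descriptor changes from R to S only because the CIP priorities of its neighbours change.

**Route**

Step 1
Reactants: 1 3,4-dibromofuran; 2 furan-3-carbaldehyde
Product: 4 (4-bromofuran-3-yl)(furan-3-yl)methanol (racemic), via 4-bromo-3-furyllithium 3 (not isolated)
Conditions: n-BuLi (1.0 equiv), Et2O, −78 °C; then 2, −78 °C; H2O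
Reagents that add atoms: none
Why: Bromine–lithium exchange with one equivalent of n-BuLi at −78 °C should cleanly give the monolithio furan, which adds 1,2 to the aldehyde; the carbinol center is racemic and is removed in step 2.

Step 2
Reactants: 4 (4-bromofuran-3-yl)(furan-3-yl)methanol
Product: 5 3-bromo-4-(furan-3-ylmethyl)furan
Conditions: Et3SiH (3 equiv), CF3CO2H (3 equiv), CH2Cl2 (dilute), −20 to 0 °C
Reagents that add atoms: none
Why: Ionic hydrogenation, in which the acid ionises the carbinol to a cation stabilised by two 3-furyl groups and excess silane should trap it by hydride transfer before it can alkylate another furan.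

Step 3
Reactants: 5 3-bromo-4-(furan-3-ylmethyl)furan
Product: 7 4-(furan-3-ylmethyl)furan-3-carbaldehyde, via 4-(furan-3-ylmethyl)-3-furyllithium 6 (not isolated)
Conditions: n-BuLi, THF, −78 °C; then DMF, −78 to 0 °C; H2O
Reagents that add atoms: N,N-dimethylformamide, CN(C)C=O
Why: Bromine–lithium exchange followed by formylation of the aryllithium with DMF, kept at −78 °C so that the 3-lithiofuran does not isomerise to the 2-lithio species.

Step 4
Reactants: 7 4-(furan-3-ylmethyl)furan-3-carbaldehyde
Product: 8 3-(furan-3-ylmethyl)-4-[(E)-2-iodoethenyl]furan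
Conditions: CHI3 (2 equiv), CrCl2 (6 equiv), THF/1,4-dioxane, 0 °C to rt, dark
Reagents that add atoms: iodoform, IC(I)I
Why: Takai iodoolefination, in which the geminal dichromium species made from CHI3 and divalent chromium adds to the aldehyde and eliminates to the (E)-vinyl iodide, reliably E-selective for aromatic aldehydes and inert toward furans.

Step 5
Reactants: 9 (R)-3-bromo-2-methylpropan-1-ol
Product: 10 tert-butyl{[(2R)-3-bromo-2-methylpropyl]oxy}dimethylsilane
Conditions: TBSCl, imidazole, CH2Cl2, 0 °C to rt
Reagents that add atoms: tert-butyldimethylsilyl chloride, CC(C)(C)[Si](C)(C)Cl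
Why: Standard silylation of a primary alcohol, needed so that the hydroxyl does not quench the Grignard reagent of step 6.

Step 6
Reactants: 10 tert-butyl{[(2R)-3-bromo-2-methylpropyl]oxy}dimethylsilane; 11 (4-bromobut-1-yn-1-yl)trimethylsilane
Product: 13 tert-butyldimethyl{[(2S)-2-methyl-7-(trimethylsilyl)hept-6-yn-1-yl]oxy}silane, via 4-(trimethylsilyl)but-3-ynylmagnesium bromide 12 (not isolated)
Conditions: 11, Mg, THF, rt; then 10, Li2CuCl4 (3 mol%), THF/NMP, 0 °C to rt
Reagents that add atoms: none
Why: Kochi-type copper-catalysed sp3–sp3 coupling of a primary alkyl bromide with a primary alkyl Grignard reagent; the stereocenter is β to the reacting carbon and is not touched.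

Step 7
Reactants: 13 tert-butyldimethyl{[(2S)-2-methyl-7-(trimethylsilyl)hept-6-yn-1-yl]oxy}silane
Product: 14 (2S)-2-methylhept-6-yn-1-ol
Conditions: Bu4NF (3 equiv), wet THF, rt
Reagents that add atoms: none
Why: Fluoride should cleave the O–Si bond of the silyl ether and the C(sp)–Si bond of the alkynylsilane in one operation.

Step 8
Reactants: 14 (2S)-2-methylhept-6-yn-1-ol; 8 3-(furan-3-ylmethyl)-4-[(E)-2-iodoethenyl]furan
Product: 16 (2S,6E,8E)-9-[4-(furan-3-ylmethyl)furan-3-yl]-2,6-dimethylnona-6,8-dien-1-ol, via alkenyldimethylalane 15 (not isolated)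
Conditions: AlMe3 (3 equiv), Cp2ZrCl2 (0.25 equiv), CH2Cl2, 0 °C to rt; volatiles removed; then 8, Pd(PPh3)4 (5 mol%), ZnCl2 (cat.), THF, rt; aq. Rochelle salt
Reagents that add atoms: trimethylaluminium, C[Al](C)C
Why: Negishi zirconium-catalysed carboalumination adds methyl and aluminium syn across the terminal alkyne with aluminium on the terminal carbon, and the alkenylalane then couples with the vinyl iodide under zerovalent palladium with retention at both partners, so the (E,E)-diene should result; the hydroxyl is carried as its aluminium alkoxide.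

Step 9
Reactants: 16 (2S,6E,8E)-9-[4-(furan-3-ylmethyl)furan-3-yl]-2,6-dimethylnona-6,8-dien-1-ol
Product: 17 (2S,6E,8E)-9-[4-(furan-3-ylmethyl)furan-3-yl]-2,6-dimethylnona-6,8-dienal
Conditions: Dess–Martin periodinane, NaHCO3, CH2Cl2, 0 °C to rt
Reagents that add atoms: none
Why: Dess–Martin oxidation under buffered, non-basic conditions should give the α-branched aldehyde without epimerisation and leave the furans and the diene alone.

Step 10
Reactants: 17 (2S,6E,8E)-9-[4-(furan-3-ylmethyl)furan-3-yl]-2,6-dimethylnona-6,8-dienal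
Product: 18 3-[(1E,3E,8S)-10,10-dibromo-4,8-dimethyldeca-1,3,9-trien-1-yl]-4-(furan-3-ylmethyl)furan
Conditions: CBr4, PPh3, Zn dust, CH2Cl2, rt (reagent preformed); then 17, 0 °C to rt
Reagents that add atoms: carbon tetrabromide, BrC(Br)(Br)Br
Why: Corey–Fuchs dibromoolefination (Wittig reaction of Ph3P=CBr2) in its neutral zinc variant, which exposes the epimerisable α-center to neither base nor acid.

Step 11
Reactants: 18 3-[(1E,3E,8S)-10,10-dibromo-4,8-dimethyldeca-1,3,9-trien-1-yl]-4-(furan-3-ylmethyl)furan
Product: 20 (4S,8E,10E)-11-[4-(furan-3-ylmethyl)furan-3-yl]-4,8-dimethylundeca-8,10-dien-2-ynal, via lithium acetylide 19 (not isolated)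
Conditions: n-BuLi (2.05 equiv), THF, −78 °C; then DMF, −78 to 0 °C; inverse quench into cold aq. KH2PO4
Reagents that add atoms: N,N-dimethylformamide, CN(C)C=O
Why: Second stage of the Corey–Fuchs sequence (bromine–lithium exchange, Fritsch–Buttenberg–Wiechell rearrangement, deprotonation) gives the lithium acetylide, which DMF formylates; the inverse buffered quench keeps liberated dimethylamine from adding to the ynal.

Step 12
Reactants: 20 (4S,8E,10E)-11-[4-(furan-3-ylmethyl)furan-3-yl]-4,8-dimethylundeca-8,10-dien-2-ynal; 21 methyl propanoate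
Product: 23 methyl (6S,10E,12E)-13-[4-(furan-3-ylmethyl)furan-3-yl]-3-hydroxy-2,6,10-trimethyltrideca-10,12-dien-4-ynoate (mixture at C2 and C3), via lithium enolate of methyl propanoate 22 (not isolated)
Conditions: 21, LiN(iPr)2, THF, −78 °C; then 20, −78 °C; AcOH
Reagents that add atoms: none
Why: Aldol addition of a lithium ester enolate to the highly electrophilic ynal at −78 °C should outrun conjugate addition and γ-deprotonation, so the propargylic stereocenter is safe; the two new centers form unselectively and are erased in steps 13 and 14.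

Step 13
Reactants: 23 methyl (6S,10E,12E)-13-[4-(furan-3-ylmethyl)furan-3-yl]-3-hydroxy-2,6,10-trimethyltrideca-10,12-dien-4-ynoate
Product: 24 methyl (6S,10E,12E)-13-[4-(furan-3-ylmethyl)furan-3-yl]-2,6,10-trimethyl-3-oxotrideca-10,12-dien-4-ynoate (C2 epimers, partly enolised)
Conditions: Dess–Martin periodinane, NaHCO3, CH2Cl2, 0 °C to rt
Reagents that add atoms: none
Why: Dess–Martin oxidation of the propargylic alcohol to the alkynyl ketone under neutral conditions, which avoids base-induced alkyne-to-allene isomerisation at the γ-stereocenter.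

Step 14
Reactants: 24 methyl (6S,10E,12E)-13-[4-(furan-3-ylmethyl)furan-3-yl]-2,6,10-trimethyl-3-oxotrideca-10,12-dien-4-ynoate
Product: 26 methyl (2E,6S,10E,12E)-13-[4-(furan-3-ylmethyl)furan-3-yl]-3-methoxy-2,6,10-trimethyltrideca-2,10,12-trien-4-ynoate, via potassium enolate 25 (not isolated)
Conditions: KN(SiMe3)2 (1.0 equiv), 18-crown-6, THF, −78 °C; then MeOTf, −78 to −40 °C
Reagents that add atoms: methyl trifluoromethanesulfonate, COS(=O)(=O)C(F)(F)F
Why: O-Alkylation of a β-keto ester enolate, in which the crown-separated potassium enolate should prefer the extended, non-chelated arrangement with the enolate oxygen anti to the ester carbonyl (the slim alkynyl group costs little next to the ester) and the hard electrophile MeOTf attacks oxygen, so the methoxy group ends trans to the ester and the alkyne cis to it (2E); as an enolate the substrate has no acidic γ-hydrogen, so the stereocenter is kept.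

Step 15
Reactants: 26 methyl (2E,6S,10E,12E)-13-[4-(furan-3-ylmethyl)furan-3-yl]-3-methoxy-2,6,10-trimethyltrideca-2,10,12-trien-4-ynoate
Product: 27 (2E,6S,10E,12E)-13-[4-(furan-3-ylmethyl)furan-3-yl]-3-methoxy-2,6,10-trimethyltrideca-2,10,12-trien-4-ynoic acid
Conditions: LiOH·H2O, THF/MeOH/H2O, rt; then cold dilute HCl to pH 4
Reagents that add atoms: lithium hydroxide, [Li+].[OH-]
Why: Saponification by acyl–oxygen cleavage, where hydroxide should attack the ester carbonyl of the β-methoxy enoate and not the enol ether or the alkyne, and the mild acidification spares the enol ether and the furans.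

Step 16
Reactants: 27 (2E,6S,10E,12E)-13-[4-(furan-3-ylmethyl)furan-3-yl]-3-methoxy-2,6,10-trimethyltrideca-2,10,12-trien-4-ynoic acid
Product: 28 (5Z)-5-{(2S,6E,8E)-9-[4-(furan-3-ylmethyl)furan-3-yl]-2,6-dimethylnona-6,8-dien-1-ylidene}-4-methoxy-3-methylfuran-2(5H)-one
Conditions: AgNO3 (10 mol%), acetone, rt, dark
Reagents that add atoms: none
Why: Monovalent silver coordinates the alkyne of 27, and the carboxyl oxygen, held cis to the alkyne by the tetrasubstituted C2=C3 enol ether, attacks the proximal alkyne carbon (C4 of the acid, C5 of ring A) from the face opposite to silver; protodeargentation of the vinylsilver with retention returns the catalyst. This is the known silver-catalysed cycloisomerisation of (Z)-2-en-4-ynoic acids to (Z)-γ-ylidenebutenolides. Ring A closes in the 5-exo-dig mode by forming the O1–C5 bond. No stereocenter is formed; the anti addition puts the ring oxygen and the side chain on the same side of the exocyclic double bond (5Z), which is also the more stable isomer, and the adjacent stereocenter is not touched under these neutral conditions. The step needs 5-exo over 6-endo closure (no 2-pyranone), and the silver catalyst, the branched sec-alkyl group that shields the distal alkyne carbon and the absence of a cation-stabilising group there should direct the oxygen to the proximal carbon. The diene and the furans bind silver only reversibly, and the reaction is run in the dark at room temperature.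

Step 17
Reactants: 28 (5Z)-5-{(2S,6E,8E)-9-[4-(furan-3-ylmethyl)furan-3-yl]-2,6-dimethylnona-6,8-dien-1-ylidene}-4-methoxy-3-methylfuran-2(5H)-one
Product: 29 (5Z)-5-{(2S,6E,8E)-9-[4-(furan-3-ylmethyl)furan-3-yl]-2,6-dimethylnona-6,8-dien-1-ylidene}-4-hydroxy-3-methylfuran-2(5H)-one (CNP0288126.1)
Conditions: LiCl (10 equiv), DMF, 90 °C; then cold dilute HCl to pH 3
Reagents that add atoms: none
Why: SN2 demethylation of the vinylogous methyl ester by chloride (the tetronate anion is a good leaving group), the usual release of a tetronic acid from its methyl ether, under salt conditions that should leave the Z-ylidene, the diene, the furans and the allylic stereocenter unchanged.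

**Compound list**

1 | 3,4-dibromofuran | Brc1cocc1Br | starting material
2 | furan-3-carbaldehyde | O=Cc1ccoc1 | starting material
3 | 4-bromo-3-furyllithium | [Li]c1cocc1Br | intermediate (not isolated)
4 | (4-bromofuran-3-yl)(furan-3-yl)methanol, racemic | OC(c1ccoc1)c1cocc1Br | intermediate
5 | 3-bromo-4-(furan-3-ylmethyl)furan | Brc1cocc1Cc1ccoc1 | intermediate
6 | 4-(furan-3-ylmethyl)-3-furyllithium | [Li]c1cocc1Cc1ccoc1 | intermediate (not isolated)
7 | 4-(furan-3-ylmethyl)furan-3-carbaldehyde | O=Cc1cocc1Cc1ccoc1 | intermediate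
8 | 3-(furan-3-ylmethyl)-4-[(E)-2-iodoethenyl]furan | I/C=C/c1cocc1Cc1ccoc1 | intermediate
9 | (R)-3-bromo-2-methylpropan-1-ol | OC[C@@H](C)CBr | starting material
10 | tert-butyl{[(2R)-3-bromo-2-methylpropyl]oxy}dimethylsilane | CC(C)(C)[Si](C)(C)OC[C@@H](C)CBr | intermediate
11 | (4-bromobut-1-yn-1-yl)trimethylsilane | C[Si](C)(C)C#CCCBr | starting material
12 | 4-(trimethylsilyl)but-3-ynylmagnesium bromide | C[Si](C)(C)C#CCC[Mg]Br | intermediate (not isolated)
13 | tert-butyldimethyl{[(2S)-2-methyl-7-(trimethylsilyl)hept-6-yn-1-yl]oxy}silane | CC(C)(C)[Si](C)(C)OC[C@@H](C)CCCC#C[Si](C)(C)C | intermediate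
14 | (2S)-2-methylhept-6-yn-1-ol | OC[C@@H](C)CCCC#C | intermediate
15 | (E)-alkenyldimethylalane from 14, oxygen bound as dimethylaluminium alkoxide | C[Al](C)OC[C@@H](C)CCC/C(C)=C/[Al](C)C | intermediate (not isolated)
16 | (2S,6E,8E)-9-[4-(furan-3-ylmethyl)furan-3-yl]-2,6-dimethylnona-6,8-dien-1-ol | OC[C@@H](C)CCC/C(C)=C/C=C/c1cocc1Cc1ccoc1 | intermediate
17 | (2S,6E,8E)-9-[4-(furan-3-ylmethyl)furan-3-yl]-2,6-dimethylnona-6,8-dienal | O=C[C@@H](C)CCC/C(C)=C/C=C/c1cocc1Cc1ccoc1 | intermediate
18 | 3-[(1E,3E,8S)-10,10-dibromo-4,8-dimethyldeca-1,3,9-trien-1-yl]-4-(furan-3-ylmethyl)furan | BrC(Br)=C[C@@H](C)CCC/C(C)=C/C=C/c1cocc1Cc1ccoc1 | intermediate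
19 | lithium acetylide of (3S,7E,9E)-10-[4-(furan-3-ylmethyl)furan-3-yl]-3,7-dimethyldeca-7,9-dien-1-yne | [Li]C#C[C@@H](C)CCC/C(C)=C/C=C/c1cocc1Cc1ccoc1 | intermediate (not isolated)
20 | (4S,8E,10E)-11-[4-(furan-3-ylmethyl)furan-3-yl]-4,8-dimethylundeca-8,10-dien-2-ynal | O=CC#C[C@@H](C)CCC/C(C)=C/C=C/c1cocc1Cc1ccoc1 | intermediate
21 | methyl propanoate | CCC(=O)OC | starting material
22 | lithium enolate of methyl propanoate | CC=C(O[Li])OC | intermediate (not isolated)
23 | methyl (6S,10E,12E)-13-[4-(furan-3-ylmethyl)furan-3-yl]-3-hydroxy-2,6,10-trimethyltrideca-10,12-dien-4-ynoate, mixture at C2 and C3 | COC(=O)C(C)C(O)C#C[C@@H](C)CCC/C(C)=C/C=C/c1cocc1Cc1ccoc1 | intermediate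
24 | methyl (6S,10E,12E)-13-[4-(furan-3-ylmethyl)furan-3-yl]-2,6,10-trimethyl-3-oxotrideca-10,12-dien-4-ynoate, C2 epimers | COC(=O)C(C)C(=O)C#C[C@@H](C)CCC/C(C)=C/C=C/c1cocc1Cc1ccoc1 | intermediate
25 | potassium enolate of 24, enolate oxygen trans to the ester | COC(=O)/C(C)=C([O-])\C#C[C@@H](C)CCC/C(C)=C/C=C/c1cocc1Cc1ccoc1.[K+] | intermediate (not isolated)
26 | methyl (2E,6S,10E,12E)-13-[4-(furan-3-ylmethyl)furan-3-yl]-3-methoxy-2,6,10-trimethyltrideca-2,10,12-trien-4-ynoate | COC(=O)/C(C)=C(OC)\C#C[C@@H](C)CCC/C(C)=C/C=C/c1cocc1Cc1ccoc1 | intermediate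
27 | (2E,6S,10E,12E)-13-[4-(furan-3-ylmethyl)furan-3-yl]-3-methoxy-2,6,10-trimethyltrideca-2,10,12-trien-4-ynoic acid | OC(=O)/C(C)=C(OC)\C#C[C@@H](C)CCC/C(C)=C/C=C/c1cocc1Cc1ccoc1 | intermediate (key-step precursor)
28 | (5Z)-5-{(2S,6E,8E)-9-[4-(furan-3-ylmethyl)furan-3-yl]-2,6-dimethylnona-6,8-dien-1-ylidene}-4-methoxy-3-methylfuran-2(5H)-one | CC1=C(OC)/C(=C/[C@@H](C)CCC/C(C)=C/C=C/c2cocc2Cc2ccoc2)OC1=O | intermediate (key-step product)
29 | (5Z)-5-{(2S,6E,8E)-9-[4-(furan-3-ylmethyl)furan-3-yl]-2,6-dimethylnona-6,8-dien-1-ylidene}-4-hydroxy-3-methylfuran-2(5H)-one | CC1=C(O)/C(=C/[C@@H](C)CCC/C(C)=C/C=C/c2cocc2Cc2ccoc2)OC1=O | target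

**Count and risks**

Total step count: 17. Longest linear sequence: 14 steps (steps 1–4 and 8–17, from 1 to 29); the branch from 9 is 13 steps.

Steps most likely to fail:

Step 14. The enolate may be methylated on carbon C2 instead of oxygen, may give the enol ether with the methoxy group cis to the ester (which cannot close ring A), or may add through its ester oxygen to the alkyne before it is trapped. The fallback fixes the enol ether geometry before the C3–C4 bond is made. It sets out from 18: n-BuLi (2 equiv, THF, −78 °C) gives 19, and iodine then gives 3-(furan-3-ylmethyl)-4-[(1E,3E,8S)-10-iodo-4,8-dimethyldeca-1,3-dien-9-yn-1-yl]furan F1. Separately, methyl propanoate 21 is formylated (NaH, HCO2Me) to methyl 2-methyl-3-oxopropanoate F2 and O-methylated (Me2SO4, K2CO3) to methyl (2E)-3-methoxy-2-methylprop-2-enoate F3. Lithiation of F3 at C3 (LiN(iPr)2, THF, −95 °C; lithium is held cis to the ester by chelation) and quenching with Bu3SnCl should give methyl (2Z)-3-methoxy-2-methyl-3-(tributylstannyl)prop-2-enoate F4. Stille coupling of F1 with F4 (Pd(PPh3)4, CuI, DMF, rt) proceeds with retention and should deliver the alkyne cis to the ester. The route is rejoined at 26, and steps 11 to 14 are replaced.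

Step 16. The carboxyl oxygen may close on the distal alkyne carbon (6-endo, giving a 2-pyranone), or turnover may stall because the diene and furans hold the silver. The fallback builds the ylidene by aldol condensation onto a preformed tetronate. It sets out from 17: 4-methoxy-3-methylfuran-2(5H)-one F5 is deprotonated at C5 (LiN(iPr)2, THF, −78 °C) and added to 17 to give 5-{(2S,6E,8E)-9-[4-(furan-3-ylmethyl)furan-3-yl]-1-hydroxy-2,6-dimethylnona-6,8-dien-1-yl}-4-methoxy-3-methylfuran-2(5H)-one F6. Mesylation (MsCl, Et3N, CH2Cl2, 0 °C) gives the methanesulfonate of that alcohol F7, and elimination with DBU should give the more stable Z-ylidene. The route is rejoined at 28, and steps 10 to 16 are replaced.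

Step 2. The difurylmethyl cation may alkylate furan rings of other molecules (oligomerisation), or the acid may degrade the furans before hydride transfer. The fallback forms the CH2 bridge by cross-coupling and needs no carbinol. It sets out from 1: after the exchange of step 1 to 3, ZnCl2 gives (4-bromofuran-3-yl)zinc chloride F8. Negishi coupling of F8 with 3-(bromomethyl)furan (Pd(PPh3)4, THF, rt) should work because the benzylic-type C–Br bond adds to zerovalent palladium much faster than the furyl C–Br bond. The route is rejoined at 5, and steps 1 and 2 are replaced.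

Further compounds
F1 | step 14 | 3-(furan-3-ylmethyl)-4-[(1E,3E,8S)-10-iodo-4,8-dimethyldeca-1,3-dien-9-yn-1-yl]furan | IC#C[C@@H](C)CCC/C(C)=C/C=C/c1cocc1Cc1ccoc1
F2 | step 14 | methyl 2-methyl-3-oxopropanoate | COC(=O)C(C)C=O
F3 | step 14 | methyl (2E)-3-methoxy-2-methylprop-2-enoate | COC(=O)/C(C)=C/OC
F4 | step 14 | methyl (2Z)-3-methoxy-2-methyl-3-(tributylstannyl)prop-2-enoate | COC(=O)/C(C)=C(OC)\[Sn](CCCC)(CCCC)CCCC
F5 | step 16 | 4-methoxy-3-methylfuran-2(5H)-one | COC1=C(C)C(=O)OC1
F6 | step 16 | 5-{(2S,6E,8E)-9-[4-(furan-3-ylmethyl)furan-3-yl]-1-hydroxy-2,6-dimethylnona-6,8-dien-1-yl}-4-methoxy-3-methylfuran-2(5H)-one, diastereomer mixture | COC1=C(C)C(=O)OC1C(O)[C@@H](C)CCC/C(C)=C/C=C/c1cocc1Cc1ccoc1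
F7 | step 16 | methanesulfonate of F6 | COC1=C(C)C(=O)OC1C(OS(C)(=O)=O)[C@@H](C)CCC/C(C)=C/C=C/c1cocc1Cc1ccoc1
F8 | step 2 | (4-bromofuran-3-yl)zinc chloride | Cl[Zn]c1cocc1Br
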